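**Plan**

1. Cuts (ring locants: C1 = CH bearing the acyl chain, C2 = CH bearing the 3,4-dimethoxyphenyl group, C3=C4 = ring alkene, C5 = CH2, C6 = CH bearing the 4-hydroxy-3-methoxyphenyl group): first the enolised 1,3-diketone between the ring-bound carbonyl carbon and the central CH (acid 14 + enone 16); then the ring bond C1–C2 by a retro-[3,3] shift; then the resulting δ-lactone at its alkynyl–carbonyl and aryl–CH bonds.
2. Enabling feature: O=C–C1–C2–C3=C4 is a γ,δ-unsaturated carbonyl array, and C4 is tied back to C1 through C5–C6. The carboxyl carbon on C1 and an oxygen on C4 therefore fit into a temporary six-membered lactone whose silyl ketene acetal can rearrange only through a boat.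
3. Forward order: conjugate arylation gives the aryl lactone; an arylacetylene extends the chain; oxidation rebuilds a lactone (temporary ring); semi-reduction gives the Z-alkene; the Claisen ring contraction builds the carbocycle and removes the lactone; enolate acylation and desilylation finish.
4. Stereochemistry: C6 from the Rh/(R)-BINAP arylation; the carbinol centre from Ru-TsDPEN transfer hydrogenation; C1 and C2 by chirality transfer from that carbinol in the [3,3] step (Z-alkene plus trans-lactone give 1,2-trans and 1,6-cis), the carbinol centre being consumed.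

Key step: step 7

Assumption: the enolised 1,3-diketone is one of freely interconverting tautomers, so only its constitution is built. The ring centres are read from the SMILES as (1S,2S,6S): acyl group trans to the 3,4-dimethoxyphenyl group and cis to the 4-hydroxy-3-methoxyphenyl group.

**Route**

Step 1
Reactants: 1 5,6-dihydro-2H-pyran-2-one; 2 (4-hydroxy-3-methoxyphenyl)boronic acid
Product: 3 (4R)-4-(4-hydroxy-3-methoxyphenyl)oxan-2-one
Conditions: Rh(acac)(C2H4)2 (3 mol%), (R)-BINAP, 2 (3 equiv), dioxane/H2O 10:1, 100 °C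
Reagents that add atoms: none
Why: Rhodium-catalysed asymmetric 1,4-addition of an arylboronic acid to a cyclic enoate (Hayashi–Miyaura reaction); the (R)-BINAP arylrhodium species (monovalent rhodium) is expected, by the established facial model for cyclic enoates, to give the (R)-lactone and so set the future C6 (the antipodal ligand would give the mirror image).

Step 2
Reactants: 3
Product: 4 (4R)-4-[4-(tert-butyldimethylsilyloxy)-3-methoxyphenyl]oxan-2-one
Conditions: TBSCl, imidazole, DMF, 25 °C
Reagents that add atoms: tert-butyldimethylsilyl chloride, CC(C)(C)[Si](C)(C)Cl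
Why: Standard silylation of a phenol, which masks the acidic and oxidisable OH for the organolithium, oxidation and enolate steps without touching the stereocentre.

Step 3
Reactants: 4; 5 4-ethynyl-1,2-dimethoxybenzene
Product: 7 (5R)-5-[4-(tert-butyldimethylsilyloxy)-3-methoxyphenyl]-1-(3,4-dimethoxyphenyl)-7-hydroxyhept-1-yn-3-one, via lithium acetylide 6 (not isolated)
Conditions: 5, n-BuLi, THF, −78 °C; then 4, −78 °C; AcOH quench at −78 °C
Reagents that add atoms: none
Why: Acylation of a lithium acetylide by a lactone; the tetrahedral lithium alkoxide is stable at −78 °C, so only one addition should occur, and work-up should give the δ-hydroxy ynone (in equilibrium with its cyclic hemiketal) with the stereocentre β to the ketone and unable to epimerise.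

Step 4
Reactants: 7
Product: 8 (3R,5R)-3-[4-(tert-butyldimethylsilyloxy)-3-methoxyphenyl]-7-(3,4-dimethoxyphenyl)hept-6-yne-1,5-diol
Conditions: Ru[(R,R)-TsDPEN](p-cymene) (preformed amido complex, 2 mol%), i-PrOH, 25 °C
Reagents that add atoms: none
Why: Noyori asymmetric transfer hydrogenation of an alkynyl ketone, which reduces the open-chain ynone drained from the hemiketal equilibrium; the (R,R)-catalyst is expected, by analogy with simple alkyl alkynyl ketones, to give the (R)-propargylic alcohol under catalyst control.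

Step 5
Reactants: 8
Product: 9 (4S,6R)-4-[4-(tert-butyldimethylsilyloxy)-3-methoxyphenyl]-6-[(3,4-dimethoxyphenyl)ethynyl]oxan-2-one
Conditions: TEMPO (0.2 equiv), PhI(OAc)2 (2.5 equiv), CH2Cl2, 25 °C
Reagents that add atoms: none
Why: Oxoammonium-mediated oxidative lactonisation of a 1,5-diol; the primary alcohol is oxidised selectively, the aldehyde is trapped by the secondary OH as a six-membered lactol and oxidised on to the lactone, and neither stereocentre is touched, so the trans-4,6 lactone results.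

Step 6
Reactants: 9
Product: 10 (4S,6R)-4-[4-(tert-butyldimethylsilyloxy)-3-methoxyphenyl]-6-[(Z)-2-(3,4-dimethoxyphenyl)ethenyl]oxan-2-one
Conditions: H2 (1 atm), Pd/CaCO3 poisoned with Pb(OAc)2 (Lindlar catalyst), quinoline, EtOAc, 25 °C
Reagents that add atoms: none
Why: Lindlar semi-hydrogenation; syn delivery of H2 on the poisoned palladium surface should stop at the Z-alkene, whose geometry later decides the configuration at C2.

Step 7
Reactants: 10
Product: 14 (1S,2S,6S)-6-[4-(tert-butyldimethylsilyloxy)-3-methoxyphenyl]-2-(3,4-dimethoxyphenyl)cyclohex-3-ene-1-carboxylic acid, via lithium enolate 11 (not isolated), via silyl ketene acetal 12 (not isolated), via trimethylsilyl ester 13 (not isolated)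
Conditions: Me3SiCl/Et3N (premixed), LiN(i-Pr)2, THF, −78 to 25 °C; then toluene, 105 °C; then 1 M HCl, THF, 0 °C
Reagents that add atoms: none
Why: Kinetic α-deprotonation of the lactone and O-silylation give cyclic ketene acetal 12, in which C1=C(OSi)–O–C4–C3=C2 is a complete 1,5-diene array, and heating should trigger a concerted suprafacial [3,3] sigmatropic shift that forms the C1–C2 σ bond while the allylic C4–O bond breaks and the double bond moves to C3=C4, giving silyl ester 13 and, after hydrolysis, acid 14. The closest known reaction type is the Ireland–Claisen rearrangement of silyl ketene acetals of 6-alkenyl δ-lactones, which contracts the lactone to a cyclohex-3-ene-1-carboxylic acid. The carbocycle closes in a pericyclic mode in which the two-atom bridge C5–C6 between the termini of the array excludes a chair and enforces a boat-like transition state shaped like bicyclo[2.2.2]octane. C1 and C2 are set by transfer of chirality from the (R)-carbinol carbon, which is consumed: the carboxyl carbon stays on the ring face from which the lactone oxygen departs, and in the boat the Z-placed aryl group is turned to the opposite face, so CO2H and the 3,4-dimethoxyphenyl group end trans. The existing aryl-bearing centre C6 is untouched and, being trans to the alkenyl group in 10, sits exo on the boat and ends cis to CO2H, which completes the (1S,2S,6S) pattern. The step needs the rearrangement to outrun desilylation or ionisation of the allylic ester, which in situ silylation, the non-polar medium and the unstrained exo position of the C6 aryl group should secure, while diastereospecificity follows from the defined Z geometry and the single possible boat.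

Step 8
Reactants: 15 (E)-4-(4-hydroxy-3-methoxyphenyl)but-3-en-2-one (dehydrozingerone)
Product: 16 (E)-4-[4-(tert-butyldimethylsilyloxy)-3-methoxyphenyl]but-3-en-2-one
Conditions: TBSCl, imidazole, DMF, 25 °C
Reagents that add atoms: tert-butyldimethylsilyl chloride, CC(C)(C)[Si](C)(C)Cl
Why: Standard phenol silylation, which removes the acidic OH so that the methyl ketone can be converted cleanly into its lithium enolate.

Step 9
Reactants: 14; 16
Product: 19 (2Z,4E)-1-[(1S,2S,6S)-6-[4-(tert-butyldimethylsilyloxy)-3-methoxyphenyl]-2-(3,4-dimethoxyphenyl)cyclohex-3-en-1-yl]-5-[4-(tert-butyldimethylsilyloxy)-3-methoxyphenyl]-3-hydroxypenta-2,4-dien-1-one, via acid chloride 17 (not isolated), via lithium enolate 18 (not isolated)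
Conditions: 14, (COCl)2, cat. DMF, CH2Cl2, 0 to 25 °C, evaporate; 16 (2.2 equiv), LiN(SiMe3)2 (2.2 equiv), THF, −78 °C; add 17, −78 to −40 °C; AcOH quench
Reagents that add atoms: none
Why: Crossed Claisen-type C-acylation of a ketone lithium enolate by an acid chloride; the second equivalent of enolate converts the product into its diketonate, which shields C1 from deprotonation, and at −78 °C acylation should outrun ketene formation so the C1 configuration is kept.

Step 10
Reactants: 19
Product: 20 (2Z,4E)-1-[(1S,2S,6S)-2-(3,4-dimethoxyphenyl)-6-(4-hydroxy-3-methoxyphenyl)cyclohex-3-en-1-yl]-3-hydroxy-5-(4-hydroxy-3-methoxyphenyl)penta-2,4-dien-1-one (target)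
Conditions: Bu4NF (2.5 equiv), AcOH (2.5 equiv), THF, 0 °C
Reagents that add atoms: none
Why: Fluoride cleavage of both aryl silyl ethers under acetic acid buffering, which should spare the base-sensitive enolised diketone, the alkenes and the epimerisable C1.

**Compound list**

1 | 5,6-dihydro-2H-pyran-2-one | O=C1C=CCCO1 | starting material
2 | (4-hydroxy-3-methoxyphenyl)boronic acid | COc1cc(B(O)O)ccc1O | starting material
3 | (4R)-4-(4-hydroxy-3-methoxyphenyl)oxan-2-one | O=C1C[C@H](c2ccc(O)c(OC)c2)CCO1 | intermediate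
4 | (4R)-4-[4-(tert-butyldimethylsilyloxy)-3-methoxyphenyl]oxan-2-one | O=C1C[C@H](c2ccc(O[Si](C)(C)C(C)(C)C)c(OC)c2)CCO1 | intermediate
5 | 4-ethynyl-1,2-dimethoxybenzene | C#Cc1ccc(OC)c(OC)c1 | starting material
6 | lithium (3,4-dimethoxyphenyl)acetylide | [Li+].[C-]#Cc1ccc(OC)c(OC)c1 | intermediate (not isolated)
7 | (5R)-5-[4-(tert-butyldimethylsilyloxy)-3-methoxyphenyl]-1-(3,4-dimethoxyphenyl)-7-hydroxyhept-1-yn-3-one | COc1ccc(C#CC(=O)C[C@H](c2ccc(O[Si](C)(C)C(C)(C)C)c(OC)c2)CCO)cc1OC | intermediate
8 | (3R,5R)-3-[4-(tert-butyldimethylsilyloxy)-3-methoxyphenyl]-7-(3,4-dimethoxyphenyl)hept-6-yne-1,5-diol | COc1ccc(C#C[C@H](O)C[C@H](c2ccc(O[Si](C)(C)C(C)(C)C)c(OC)c2)CCO)cc1OC | intermediate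
9 | (4S,6R)-4-[4-(tert-butyldimethylsilyloxy)-3-methoxyphenyl]-6-[(3,4-dimethoxyphenyl)ethynyl]oxan-2-one | O=C1C[C@@H](c2ccc(O[Si](C)(C)C(C)(C)C)c(OC)c2)C[C@H](C#Cc2ccc(OC)c(OC)c2)O1 | intermediate
10 | (4S,6R)-4-[4-(tert-butyldimethylsilyloxy)-3-methoxyphenyl]-6-[(Z)-2-(3,4-dimethoxyphenyl)ethenyl]oxan-2-one | O=C1C[C@@H](c2ccc(O[Si](C)(C)C(C)(C)C)c(OC)c2)C[C@H](/C=C\c2ccc(OC)c(OC)c2)O1 | intermediate
11 | lithium enolate of lactone 10 | [Li+].[O-]C1=C[C@@H](c2ccc(O[Si](C)(C)C(C)(C)C)c(OC)c2)C[C@H](/C=C\c2ccc(OC)c(OC)c2)O1 | intermediate (not isolated)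
12 | trimethylsilyl ketene acetal of lactone 10 | C[Si](C)(C)OC1=C[C@@H](c2ccc(O[Si](C)(C)C(C)(C)C)c(OC)c2)C[C@H](/C=C\c2ccc(OC)c(OC)c2)O1 | intermediate (not isolated)
13 | trimethylsilyl (1S,2S,6S)-6-[4-(tert-butyldimethylsilyloxy)-3-methoxyphenyl]-2-(3,4-dimethoxyphenyl)cyclohex-3-ene-1-carboxylate | C[Si](C)(C)OC(=O)[C@@H]1[C@@H](c2ccc(OC)c(OC)c2)C=CC[C@@H]1c3ccc(O[Si](C)(C)C(C)(C)C)c(OC)c3 | intermediate (not isolated)
14 | (1S,2S,6S)-6-[4-(tert-butyldimethylsilyloxy)-3-methoxyphenyl]-2-(3,4-dimethoxyphenyl)cyclohex-3-ene-1-carboxylic acid | OC(=O)[C@@H]1[C@@H](c2ccc(OC)c(OC)c2)C=CC[C@@H]1c3ccc(O[Si](C)(C)C(C)(C)C)c(OC)c3 | intermediate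
15 | (E)-4-(4-hydroxy-3-methoxyphenyl)but-3-en-2-one | CC(=O)/C=C/c1ccc(O)c(OC)c1 | starting material
16 | (E)-4-[4-(tert-butyldimethylsilyloxy)-3-methoxyphenyl]but-3-en-2-one | CC(=O)/C=C/c1ccc(O[Si](C)(C)C(C)(C)C)c(OC)c1 | intermediate
17 | (1S,2S,6S)-6-[4-(tert-butyldimethylsilyloxy)-3-methoxyphenyl]-2-(3,4-dimethoxyphenyl)cyclohex-3-ene-1-carbonyl chloride | ClC(=O)[C@@H]1[C@@H](c2ccc(OC)c(OC)c2)C=CC[C@@H]1c3ccc(O[Si](C)(C)C(C)(C)C)c(OC)c3 | intermediate (not isolated)
18 | lithium enolate of ketone 16 | [Li+].[O-]C(=C)/C=C/c1ccc(O[Si](C)(C)C(C)(C)C)c(OC)c1 | intermediate (not isolated)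
19 | (2Z,4E)-1-[(1S,2S,6S)-6-[4-(tert-butyldimethylsilyloxy)-3-methoxyphenyl]-2-(3,4-dimethoxyphenyl)cyclohex-3-en-1-yl]-5-[4-(tert-butyldimethylsilyloxy)-3-methoxyphenyl]-3-hydroxypenta-2,4-dien-1-one | COc1cc(/C=C/C(O)=C/C(=O)[C@@H]2[C@@H](c3ccc(OC)c(OC)c3)C=CC[C@@H]2c2ccc(O[Si](C)(C)C(C)(C)C)c(OC)c2)ccc1O[Si](C)(C)C(C)(C)C | intermediate
20 | (2Z,4E)-1-[(1S,2S,6S)-2-(3,4-dimethoxyphenyl)-6-(4-hydroxy-3-methoxyphenyl)cyclohex-3-en-1-yl]-3-hydroxy-5-(4-hydroxy-3-methoxyphenyl)penta-2,4-dien-1-one | COc1cc(/C=C/C(O)=C/C(=O)[C@@H]2[C@@H](c3ccc(OC)c(OC)c3)C=CC[C@@H]2c2ccc(O)c(OC)c2)ccc1O | target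

**Step count and risks**

Total step count: 10. Longest linear sequence: 9 (steps 1 to 7, 9 and 10); step 8 is a one-step side branch.

Steps most likely to fail:

1. Step 7. The boat transition state eclipses the Z-aryl group with the C5–C6 tether, so the sigmatropic shift may be slower than desilylation, hydrolysis or ionisation of the allylic C–O bond of the ketene acetal. The fallback sets out from 4 and comes back at 14; it builds C1 and C2 in an open chain under catalyst control and closes the ring at the alkene instead.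
   - Reduction of 4 with i-Bu2AlH (CH2Cl2, −78 °C) should give the lactol (4R)-4-[4-(tert-butyldimethylsilyloxy)-3-methoxyphenyl]oxan-2-ol F1.
   - Wittig methylenation with Ph3P=CH2 should give the alkenol (3S)-3-[4-(tert-butyldimethylsilyloxy)-3-methoxyphenyl]hex-5-en-1-ol F2.
   - Dess–Martin oxidation should give the aldehyde (3S)-3-[4-(tert-butyldimethylsilyloxy)-3-methoxyphenyl]hex-5-enal F3.
   - The racemic carbinol 1-(3,4-dimethoxyphenyl)prop-2-en-1-ol F4 is made from 3,4-dimethoxybenzaldehyde and vinylmagnesium bromide.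
   - Iridium/amine dual-catalytic α-allylation of F3 with F4 ([Ir(cod)Cl]2, a chiral phosphoramidite–olefin ligand, a diarylprolinol silyl ether and an acid promoter, the enantiomers of ligand and amine chosen for the (2S,3S) product) should give the diene aldehyde (2S,3S)-2-[(1S)-1-[4-(tert-butyldimethylsilyloxy)-3-methoxyphenyl]but-3-en-1-yl]-3-(3,4-dimethoxyphenyl)pent-4-enal F5.
   - Ring-closing metathesis with the second-generation Grubbs catalyst RuCl2(H2IMes)(PCy3)(=CHPh) should give the aldehyde (1S,2S,6S)-6-[4-(tert-butyldimethylsilyloxy)-3-methoxyphenyl]-2-(3,4-dimethoxyphenyl)cyclohex-3-ene-1-carbaldehyde F6.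
   - Pinnick oxidation (NaClO2, NaH2PO4, 2-methylbut-2-ene, t-BuOH/H2O) returns to 14.

2. Step 9. The enolate may be acylated on oxygen, the α-branched acid chloride may form a ketene with loss of the C1 configuration, or the acid chloride may undergo intramolecular Friedel–Crafts acylation onto the neighbouring electron-rich aryl ring. The fallback sets out from 14 and comes back at 19; it reverses the polarity and uses an aldol addition followed by oxidation.
   - MeLi (2.2 equiv, Et2O, 0 °C) should convert the acid into the methyl ketone 1-[(1S,2S,6S)-6-[4-(tert-butyldimethylsilyloxy)-3-methoxyphenyl]-2-(3,4-dimethoxyphenyl)cyclohex-3-en-1-yl]ethan-1-one F7.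
   - The aldehyde (E)-3-[4-(tert-butyldimethylsilyloxy)-3-methoxyphenyl]prop-2-enal F8 is made from 4-hydroxy-3-methoxycinnamaldehyde with TBSCl and imidazole.
   - The kinetic lithium enolate of F7 (LiN(i-Pr)2, THF, −78 °C, deprotonation at CH3 rather than at the hindered ring CH) should add to F8 to give the aldol product (4E)-1-[(1S,2S,6S)-6-[4-(tert-butyldimethylsilyloxy)-3-methoxyphenyl]-2-(3,4-dimethoxyphenyl)cyclohex-3-en-1-yl]-5-[4-(tert-butyldimethylsilyloxy)-3-methoxyphenyl]-3-hydroxypent-4-en-1-one F9, as a mixture of carbinol epimers.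
   - Dess–Martin oxidation of the allylic alcohol gives 19.

3. Step 6. Palladium may over-reduce the alkene, cleave the propargylic or allylic acyloxy C–O bond by hydrogenolysis, or isomerise the Z-alkene to E. The fallback sets out from 8 and comes back at 10; it makes the cis-alkene before the lactone, by electron transfer from a metal instead of catalytic hydrogenation.
   - Zinc activated with Cu(OAc)2 and AgNO3 in MeOH/H2O should reduce the conjugated propargylic alcohol strictly cis to the enediol (3R,5R,6Z)-3-[4-(tert-butyldimethylsilyloxy)-3-methoxyphenyl]-7-(3,4-dimethoxyphenyl)hept-6-ene-1,5-diol F10.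
   - The TEMPO/PhI(OAc)2 oxidative lactonisation of step 5, applied to F10, gives 10.

**Further compounds**

F1 | step 7 | (4R)-4-[4-(tert-butyldimethylsilyloxy)-3-methoxyphenyl]oxan-2-ol (anomer mixture) | OC1C[C@H](c2ccc(O[Si](C)(C)C(C)(C)C)c(OC)c2)CCO1
F2 | step 7 | (3S)-3-[4-(tert-butyldimethylsilyloxy)-3-methoxyphenyl]hex-5-en-1-ol | C=CC[C@H](c1ccc(O[Si](C)(C)C(C)(C)C)c(OC)c1)CCO
F3 | step 7 | (3S)-3-[4-(tert-butyldimethylsilyloxy)-3-methoxyphenyl]hex-5-enal | C=CC[C@H](c1ccc(O[Si](C)(C)C(C)(C)C)c(OC)c1)CC=O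
F4 | step 7 | rac-1-(3,4-dimethoxyphenyl)prop-2-en-1-ol | C=CC(O)c1ccc(OC)c(OC)c1
F5 | step 7 | (2S,3S)-2-[(1S)-1-[4-(tert-butyldimethylsilyloxy)-3-methoxyphenyl]but-3-en-1-yl]-3-(3,4-dimethoxyphenyl)pent-4-enal | O=C[C@@H]([C@@H](c1ccc(O[Si](C)(C)C(C)(C)C)c(OC)c1)CC=C)[C@@H](c1ccc(OC)c(OC)c1)C=C
F6 | step 7 | (1S,2S,6S)-6-[4-(tert-butyldimethylsilyloxy)-3-methoxyphenyl]-2-(3,4-dimethoxyphenyl)cyclohex-3-ene-1-carbaldehyde | O=C[C@@H]1[C@@H](c2ccc(OC)c(OC)c2)C=CC[C@@H]1c3ccc(O[Si](C)(C)C(C)(C)C)c(OC)c3
F7 | step 9 | 1-[(1S,2S,6S)-6-[4-(tert-butyldimethylsilyloxy)-3-methoxyphenyl]-2-(3,4-dimethoxyphenyl)cyclohex-3-en-1-yl]ethan-1-one | CC(=O)[C@@H]1[C@@H](c2ccc(OC)c(OC)c2)C=CC[C@@H]1c3ccc(O[Si](C)(C)C(C)(C)C)c(OC)c3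
F8 | step 9 | (E)-3-[4-(tert-butyldimethylsilyloxy)-3-methoxyphenyl]prop-2-enal | O=C/C=C/c1ccc(O[Si](C)(C)C(C)(C)C)c(OC)c1
F9 | step 9 | (4E)-1-[(1S,2S,6S)-6-[4-(tert-butyldimethylsilyloxy)-3-methoxyphenyl]-2-(3,4-dimethoxyphenyl)cyclohex-3-en-1-yl]-5-[4-(tert-butyldimethylsilyloxy)-3-methoxyphenyl]-3-hydroxypent-4-en-1-one (carbinol epimers) | O=C(CC(O)/C=C/c1ccc(O[Si](C)(C)C(C)(C)C)c(OC)c1)[C@@H]1[C@@H](c2ccc(OC)c(OC)c2)C=CC[C@@H]1c3ccc(O[Si](C)(C)C(C)(C)C)c(OC)c3
F10 | step 6 | (3R,5R,6Z)-3-[4-(tert-butyldimethylsilyloxy)-3-methoxyphenyl]-7-(3,4-dimethoxyphenyl)hept-6-ene-1,5-diol | COc1ccc(/C=C\[C@H](O)C[C@H](c2ccc(O[Si](C)(C)C(C)(C)C)c(OC)c2)CCO)cc1OC
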